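The data were computed for an exercise; noise was put on by code.

Set two rates side by side in each flask: how fast substrate is used, and how fast target is lost.

| setting | birch | oak | Saturday's | Wednesday's | Monday's | Friday's |
|---|---|---|---|---|---|---|
| substrate | 0.38 M | 0.38 M | 0.38 M | 0.38 M | 0.38 M | 0.38 M |
| partner | 1 equiv | 1 equiv | 1.00 equiv | 1.00 equiv | 1.00 equiv | 1.00 equiv |
| protic impurity | 0.13 M | 0.29 M | 0.190 M | 0.190 M | 0.190 M | 0.190 M |
| temperature | 70 °C | 90 °C | 105 °C |  | 90 °C | 75 °C |
| remark | run made earlier | run made earlier |  | at 105 °C until 15 h, from then on at 75 °C |  |  |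
| time |  |  | 3.0 d | 3.0 d | 3.0 d | 3.0 d |

| run | time / d | target / % | substrate / % |
|---|---|---|---|
| birch | 3.00 | 44 | 47 |
| birch | 6.00 | 42 | 40 |
| birch | 10.0 | 40 | 34 |
| birch | 12.0 | 33 | 36 |
| birch | 15.0 | 26 | 38 |
| oak | 1.04 | 24 | 54 |
| oak | 2.00 | 11 | 55 |
| oak | 4.00 | 4 | 56 |
| oak | 5.00 | 1 | 54 |
| oak | 6.00 | 0 | 55 |

(scatter of a reading: 1.5 percentage points)
- which flask leads in amount of target, in percent of the substrate charged ("all alike" within 1.5 percentage points) (Saturday's / Wednesday's / Monday's / Friday's / all alike)
- how much target is there at the end, in percent of the substrate charged: Saturday's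
- how much target is there at the end, in percent of the substrate charged: Wednesday's
- how much target is there at the end, in percent of the substrate charged: Monday's
- how much target is there at the end, in percent of the substrate charged: Friday's
- a reading of substrate is of its free form alone

1. How fast at the start. In the birch run substrate goes at 0.177 d⁻¹ of its charge on average over the first 3.00 d. In the hotter oak run it goes at 0.442 d⁻¹ over the first 1.04 d.

2. What slows it. Between the first two birch readings the use drops to 0.0233 d⁻¹, a factor of 7.60. Substrate then stands near 34% in the birch run and near 55% in the oak run, which holds more impurity. Interpolating to 0.190 M gives a stall at 41.9%, so I take 58.1% as the ceiling for target.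

3. The crossing. The late birch readings give a loss constant (first-order rate constant) of 0.0862 d⁻¹, and the oak readings give 0.605 d⁻¹. The birch target readings go from 44% at 3.00 d to 42% at 6.00 d, a step of 2 percentage points against a scatter of 1.5 points in each reading, so I can place the crossing, where making and loss are equal, only roughly, around that stretch of the birch run. For the estimate I let target decay from the ceiling over the whole time.

4. Temperature. I lay the whole difference between the two constants on temperature, which gives a factor of 4.32 for the step from 75 °C to 90 °C and again to 105 °C. The constants become 0.140 d⁻¹ and 2.61 d⁻¹.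

5. The loss number: the loss constant times the time, summed over the stretches, so that the surviving share is exp(−N). Saturday's has 7.84, Wednesday's 1.97, Monday's 1.82 and Friday's 0.421. Multiplying the ceiling by the survival, I reckon 0.0230%, 8.14%, 9.46% and 38.2%, in that order.

The forecast names Friday's as leader with 0.3%, 12%, 11% and 42% in the same order, saying “Target then decays roughly first-order”, and its Friday's figure is higher than mine.

The flasks give 0.119%, 9.04%, 8.77% and 38.2%, so Friday's leads.

    partner + protic impurity → quenched reagent (k = 0.00410 M⁻¹ min⁻¹, Ea = 97.0 kJ mol⁻¹)
    substrate + partner ⇌ target (K = 8.00 M⁻¹, k = 0.00380 M⁻¹ min⁻¹, Ea = 76.0 kJ mol⁻¹, ΔH = −46.0 kJ mol⁻¹)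
    target → over-reaction product (k = 4.00 × 10⁻⁴ min⁻¹, Ea = 129 kJ mol⁻¹)
    substrate + partner ⇌ isomer of the product (K = 250 M⁻¹, k = 6.40 × 10⁻⁴ M⁻¹ min⁻¹, Ea = 96.0 kJ mol⁻¹, ΔH = −24.0 kJ mol⁻¹)
    (constants at 90 °C)

Saturday's holds more target than I reckoned, though both figures are tiny. Now take the neighbour, the same flask as Saturday's read at 20 h. Its loss number is 2.18, which gives 6.59%. That neighbour holds 4.54% of target beside 32.6% of over-reaction product.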